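## Analysis of the target

Ring A is the ring that carries the 3-methylbutanoyl group: C1 bears the bridge CH2, C2 OH, C3 the acyl group, C4 OMe, C5 CH3 and C6 OH. Ring B carries the 2-methylpropanoyl group: C1' bears the bridge, C2' OH, C3' CH3, C4' OMe, C5' the acyl group and C6' OH.

- The target is a diarylmethane of two fully substituted benzene rings joined by one CH2 group. It has no other ring and no stereocentre, so the whole problem is one of substitution pattern.
- The two rings show the same 2,6-dihydroxy-4-methoxy-3-methyl-5-acylbenzyl pattern and differ only in the acyl chain. They must therefore be joined without statistical scrambling of two nearly identical halves.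
- In each ring the single O-methyl group sits on the oxygen between the acyl group and the C-methyl group. In the parent acylphloroglucinol this is the most hindered, carbonyl-chelated hydroxyl, the last one that direct alkylation reaches.
- The sensitive groups are four electron-rich phenols, two aryl ketones and the methylene bridge between two activated nuclei. Strong acid or base can cleave and scramble that bridge by retro-Friedel–Crafts processes.
- The strategy rests on reading ring A as two pieces. C2–C1–C6–C5 with the C5 methyl is a 2-substituted 3-oxopentanoate. C3–C4 is an alkyne that carries the ketone on C3 and the methoxy group on C4.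
- Forming C2–C3 and C4–C5 then builds ring A with all six substituents placed and with the methoxy group already on the correct oxygen.

## Retrosynthetic reasoning

**19 back to 18.** The last disconnection is of the two O–benzyl bonds at C2' and C6'. Benzyl ethers are chosen because they fall under neutral hydrogenolysis, which leaves the methylene bridge, the ketones and the methyl ethers alone. The forward step has only to expose two phenols.

**18 back to 10 and 16.** Ring A is cut at C2–C3 and C4–C5. This is preferred to cutting the bridge or an aryl–acyl bond because it removes an entire hexasubstituted ring in one operation. It also leaves two acyclic partners whose polarity dictates the orientation: the bis(silyloxy) ketene acetal diene 10 and the methoxy ynone 16. The forward reaction must join the methyl-bearing terminus of 10 to the methoxy carbon of 16 and the ketene acetal carbon to the acyl-bearing carbon. It must then aromatise by loss of the ketal methoxy group, so that the two silyloxy carbons become the C2 and C6 phenols.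

**10 back to 9 and 8.** The two O–Si bonds are cut in turn. The diene 10 is the doubly enolised form of the β-ketoester 8; the first silylation gives the conjugated enol ether 9 and the second, after γ-deprotonation, the ketene acetal. Nothing in the skeleton changes, so the risk of these steps is one of handling.

**8 back to 6 and 7.** The bond between the bridge CH2 and the carbon that becomes C1 of ring A is cut. That carbon is the doubly activated α-carbon of ketoester 7, and the bridge carbon is the benzylic chloride of 6. The unsymmetrical union of the two halves thus happens once, by an enolate alkylation, before ring A exists.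

**6 back to 5.** The C1'–CH2 bond is cut. C1' is the only unsubstituted ring carbon of 5 and is flanked by two benzyloxy groups and para to the methoxy group, so a chloromethylation has no regiochemical choice.

**5 back to 4, 3, 1 and 2.** The O–methyl bond, the two O–benzyl bonds and the aryl–acyl bond are cut in that order. In triol 3 the hydroxyl para to the ketone reacts first, the chelated hydroxyl next to the ring hydrogen second, and the chelated hydroxyl wedged between ketone and methyl last. Two benzylations followed by one methylation therefore place the methyl ether where the target has it. Ketone 3 comes from Friedel–Crafts acylation of 1 with 2, which can only give one monoacyl product because the two free ring positions of 1 are equivalent.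

**16 back to 12, 13 and 11.** The bond between the alkyne and the carbonyl carbon is cut. This leads to the Weinreb amide 12, made from 11, and to lithium methoxyacetylide 14, generated from acetal 13. The amide stops the addition at the ketone stage through the chelated adduct 15.

## Alternatives that were turned down

**Alternative 1:** 
- **Disconnection:** the C5'–acyl bond and the C6'–O bond of ring B are cut together. This leads back to the ortho-silylaryl triflate A2 and 2-methylpropanoic acid A3. A2 has trimethylsilyl on C5', triflate on C6', a benzyl ether on C2', and is already bridged to a dibenzylated ring A.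
- **Forward key step:** fluoride would strip silicon and triflate from A2 and leave a strained C5'–C6' triple bond. The carboxylate of A3 would add through oxygen to C6', and the aryl anion at C5' would attack the ester carbonyl. Collapse of the four-membered intermediate would leave the hydroxyl on C6' and the ketone on C5', giving the tribenzyl ether A1. Hydrogenolysis would then free the target.
- **For:** the chelated ortho-hydroxyaryl ketone is made in one nearly neutral step, without Friedel–Crafts chemistry near the bridge. The C4' methoxy group steers the nucleophile to the remote carbon C6', because the developing anion at C5' is stabilised inductively. On predictability of orientation this is at least as strong as the chosen cycloaddition.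
- **Against:** A2 is a hexasubstituted arene that must be assembled one substituent at a time. Its three ring B oxygens have to be told apart as methyl ether, benzyl ether and triflate, so the oxygen differentiation problem is moved into the precursor for both rings. The attack at C6' takes place beside the bulky diarylmethyl group. Protonation of the aryl anion by free A3 would stop at the aryl ester.
- **Comparison:** the chosen strategy makes ring A from acyclic pieces and needs selective O-alkylation on one ring only. This alternative decorates a ring that has first to be built in full, and would be clearly longer.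

**Alternative 2:** 
- **Disconnection:** ring A is cut at C3–C4, C5–C6 and C6–C1. This leads to the 4-(arylmethyl)-3-(triisopropylsilyloxy)cyclobutenone A5 and 1-methoxyprop-1-yne A6.
- **Forward key step:** on heating, A5 would open to a vinylketene, which adds to A6 in a [2+2] sense. The new cyclobutenone opens, and six-electron electrocyclisation and tautomerisation give phenol A4. In A4, C6 is the new hydroxyl, C5 methyl and C4 methoxy come from A6, C2 carries the silyl ether and C3 is unsubstituted.
- **For:** the orientation of this benzannulation with alkynyl ethers is dependable. The methoxy group arrives with the alkyne, the two ring A oxygens emerge differentiated, and A6 is a simple, stable ynol ether. On that last point it is stronger than the chosen route, whose push-pull ynone 16 is a less familiar partner.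
- **Against:** A4 lacks the acyl group. The 3-methylbutanoyl group would have to be introduced afterwards, by Friedel–Crafts acylation or Fries rearrangement at the crowded C3, in a molecule that holds an acid-labile diarylmethane bridge, a silyl ether and two benzyl ethers. A5 is the silyl enol ether of a substituted cyclobutane-1,3-dione, and its preparation adds several uncertain steps.
- **Comparison:** the chosen strategy delivers the acyl group in the ring-forming step and so avoids any Lewis-acid step after the bridge is in place.

**Alternative 3:** 
- **Disconnection:** ring B is cut between the bridge-bearing C1' and the hydroxyl-bearing C2'. This leads back to the 2-pyranone A8. Its C3 methyl, C4 methoxy and C5 2-methylpropanoyl groups become C3', C4' and C5', and a two-carbon chain on C6 links it to the dibenzylated ring A.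
- **Forward key step:** a chelating magnesium alkoxide would open the lactone to an ester and a ketone. The CH2 next to that ketone would attack the ester in a Claisen closure and, after enolisation, give the ring A dibenzyl ether A7. Hydrogenolysis would follow.
- **For:** the step imitates the polyketide origin of such rings and runs under mild conditions. The methoxy group is brought in as the vinylogous ester of the pyranone, so no phenol methylation is needed on ring B. In concept this equals the chosen strategy.
- **Against:** A8 is itself densely substituted. It needs a regioselective 4-O-methylation of a hydroxypyranone, an acylation at C5 and attachment of the arylethyl chain. Under the alkoxide the methine of the 2-methylpropanoyl group can also close onto the ester, giving a non-aromatic gem-dimethyl ring, and retro-Claisen loss of the acyl group competes. The ring A half must still be made beforehand by selective alkylation of an acylphloroglucinol.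
- **Comparison:** the chosen strategy reaches its precursor from a simple ketoester and a simple ynone in fewer, more convergent steps.

Key step: step 10

## Route

Remark on the chemistry: the (1Z,3Z) geometry written for diene 10 is the one expected from kinetic γ-deprotonation. Both double bonds become ring bonds of the arene, so a mixture of geometric isomers would serve equally.

Step 1
Reactants: 1 2,4,6-trihydroxytoluene; 2 2-methylpropanoyl chloride
Product: 3 1-(2,4,6-trihydroxy-3-methylphenyl)-2-methylpropan-1-one
Conditions: AlCl3, PhNO2/CH2Cl2, rt to 50 °C; aq HCl work-up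
Reagents that add atoms: none
Why: Friedel–Crafts acylation of a phloroglucinol nucleus; the two free ring positions of 1 are equivalent and the first acyl group deactivates the ring, so one monoketone should result.

Step 2
Reactants: 3 1-(2,4,6-trihydroxy-3-methylphenyl)-2-methylpropan-1-one
Product: 4 1-[4,6-bis(benzyloxy)-2-hydroxy-3-methylphenyl]-2-methylpropan-1-one
Conditions: BnBr (2.1 equiv), K2CO3, DMF, 0 °C to rt
Reagents that add atoms: benzyl bromide, BrCc1ccccc1
Why: Williamson ether synthesis under kinetic control; the non-chelated hydroxyl para to the ketone is the most acidic and reacts first, and of the two chelated hydroxyls the one beside the ring hydrogen is far less hindered than the one between ketone and methyl, which should stay free.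

Step 3
Reactants: 4 1-[4,6-bis(benzyloxy)-2-hydroxy-3-methylphenyl]-2-methylpropan-1-one
Product: 5 1-[4,6-bis(benzyloxy)-2-methoxy-3-methylphenyl]-2-methylpropan-1-one
Conditions: MeI, K2CO3, DMF, 50 °C
Reagents that add atoms: iodomethane, CI
Why: O-methylation of the one remaining phenol; it is chelated and hindered, so a small electrophile and warming are used, and carbonate is too weak to enolise the ketone.

Step 4
Reactants: 5 1-[4,6-bis(benzyloxy)-2-methoxy-3-methylphenyl]-2-methylpropan-1-one
Product: 6 1-[2,4-bis(benzyloxy)-3-(chloromethyl)-6-methoxy-5-methylphenyl]-2-methylpropan-1-one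
Conditions: MOMCl, ZnCl2 (cat.), CH2Cl2, 0 °C to rt; used crude
Reagents that add atoms: chloromethyl methyl ether, COCCl
Why: Blanc-type chloromethylation at the only free ring carbon, which is ortho to two benzyloxy groups and para to the methoxy group; the twisted ketone deactivates little and the mild Lewis acid should spare the benzyl ethers.

Step 5
Reactants: 6 1-[2,4-bis(benzyloxy)-3-(chloromethyl)-6-methoxy-5-methylphenyl]-2-methylpropan-1-one; 7 methyl 3-oxopentanoate
Product: 8 methyl 2-{[2,6-bis(benzyloxy)-4-methoxy-3-methyl-5-(2-methylpropanoyl)phenyl]methyl}-3-oxopentanoate (racemic)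
Conditions: 7 (1.5 equiv), NaH, THF, 0 °C; then 6, NaI (cat.), 0 to 50 °C
Reagents that add atoms: none
Why: C-alkylation of a β-ketoester sodium enolate with an activated benzylic chloride; excess 7 and the bulk of the electrophile should prevent double alkylation, and the new stereocentre is racemic and is erased in step 6.

Step 6
Reactants: 8 methyl 2-{[2,6-bis(benzyloxy)-4-methoxy-3-methyl-5-(2-methylpropanoyl)phenyl]methyl}-3-oxopentanoate
Product: 9 methyl 2-{[2,6-bis(benzyloxy)-4-methoxy-3-methyl-5-(2-methylpropanoyl)phenyl]methyl}-3-(trimethylsilyloxy)pent-2-enoate (E/Z mixture)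
Conditions: Me3SiCl, Et3N, PhMe, rt, 48–72 h; filter, concentrate
Reagents that add atoms: chlorotrimethylsilane, C[Si](C)(C)Cl
Why: Silyl enol ether formation under soft enolisation; only the β-dicarbonyl unit is acidic enough for Et3N, so the ring B ketone is untouched, and the conjugated 2-enoate is the thermodynamic product.

Step 7
Reactants: 9 methyl 2-{[2,6-bis(benzyloxy)-4-methoxy-3-methyl-5-(2-methylpropanoyl)phenyl]methyl}-3-(trimethylsilyloxy)pent-2-enoate
Product: 10 (1Z,3Z)-2-{[2,6-bis(benzyloxy)-4-methoxy-3-methyl-5-(2-methylpropanoyl)phenyl]methyl}-1-methoxy-1,3-bis(trimethylsilyloxy)penta-1,3-diene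
Conditions: LiN(iPr)2 (LDA, commercial solution), THF, −78 °C; Me3SiCl, −78 °C to rt; used crude under argon
Reagents that add atoms: chlorotrimethylsilane, C[Si](C)(C)Cl
Why: Vinylogous (γ) deprotonation of the silyloxy enoate and O-silylation of the extended ester enolate, the standard preparation of 1-alkoxy-1,3-bis(silyloxy)dienes; the ring B ketone is di-ortho-substituted and branched, so its deprotonation should be slow, and a silyl enol ether formed there would be inert in step 10 and hydrolysed in its work-up.

Step 8
Reactants: 11 3-methylbutanoyl chloride
Product: 12 N-methoxy-N,3-dimethylbutanamide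
Conditions: MeNHOMe·HCl, Et3N, CH2Cl2, 0 °C to rt
Reagents that add atoms: N,O-dimethylhydroxylamine hydrochloride, CNOC.Cl
Why: Acylation of an amine by an acid chloride (Weinreb amide formation).

Step 9
Reactants: 12 N-methoxy-N,3-dimethylbutanamide; 13 2-chloro-1,1-dimethoxyethane
Product: 16 1-methoxy-5-methylhex-1-yn-3-one, via lithium methoxyacetylide 14 (not isolated), via lithium hemiaminal alkoxide 15 (not isolated)
Conditions: Et2NH, n-BuLi, THF, 0 °C (LiNEt2, 3 equiv per 13); 13, 0 °C; then 12, −78 to −20 °C; cold aq NaH2PO4; used promptly
Reagents that add atoms: none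
Why: Twofold elimination from the chloroacetal and deprotonation give the alkoxyacetylide in situ; Weinreb ketone synthesis then stops at the chelated adduct 15, which releases the ynone only on the buffered quench.

Step 10
Reactants: 10 (1Z,3Z)-2-{[2,6-bis(benzyloxy)-4-methoxy-3-methyl-5-(2-methylpropanoyl)phenyl]methyl}-1-methoxy-1,3-bis(trimethylsilyloxy)penta-1,3-diene; 16 1-methoxy-5-methylhex-1-yn-3-one
Product: 18 1-[3-{[2,6-bis(benzyloxy)-4-methoxy-3-methyl-5-(2-methylpropanoyl)phenyl]methyl}-2,4-dihydroxy-6-methoxy-5-methylphenyl]-3-methylbutan-1-one, via cyclohexadiene cycloadduct 17 (not isolated)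
Conditions: 16 (2 equiv), PhMe, 25 to 90 °C (sealed); then 1 M HCl, THF, rt
Reagents that add atoms: none
Why: The electron-rich diene 10 and the acetylenic ketone 16 should combine in a thermal normal-demand [4+2] cycloaddition, the closest known reaction type being the Diels–Alder aromatisation of 1-alkoxy-1,3-bis(silyloxy)dienes with acetylenic ketones and esters to resorcinols. Bond formation is expected to be asynchronous: the CH(CH3) terminus of 10, which has the largest HOMO coefficient, leads onto the methoxy-bearing alkyne carbon of 16, the conjugate position made electrophilic by the carbonyl group, and the ketene acetal carbon closes onto the α-carbon; in the stepwise limit this is a Mukaiyama–Michael addition followed by a 6-exo-trig closure. Ring A is thus closed by cycloaddition with formation of C4–C5 and C2–C3, giving the cyclohexa-1,4-diene 17. On acidic work-up the silyl methyl ketal of 17 ionises, the methoxy group leaves as methanol together with the hydrogen on the methyl-bearing sp3 carbon, and both silyl ethers are hydrolysed, so the arene 18 forms irreversibly. The two sp3 centres of 17 are destroyed, so no stereocontrol is needed. The step needs regioselectivity, which the matched polarisation of the partners secures, since the reverse orientation would join the nucleophilic diene terminus to the electron-rich α-carbon of the ynone. It also needs chemoselectivity for the alkyne over the carbonyl groups, which the absence of a Lewis acid and the shielding of the ring B ketone by its two ortho substituents secure. A methoxyalkyne, unlike an ethoxyalkyne, has no retro-ene path on heating.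

Step 11
Reactants: 18 1-[3-{[2,6-bis(benzyloxy)-4-methoxy-3-methyl-5-(2-methylpropanoyl)phenyl]methyl}-2,4-dihydroxy-6-methoxy-5-methylphenyl]-3-methylbutan-1-one
Product: 19 1-[3-{[2,6-dihydroxy-4-methoxy-3-methyl-5-(2-methylpropanoyl)phenyl]methyl}-2,4-dihydroxy-6-methoxy-5-methylphenyl]-3-methylbutan-1-one (CNP0265841.0)
Conditions: H2 (1 atm), 10% Pd/C, EtOAc/MeOH, rt
Reagents that add atoms: none
Why: Hydrogenolysis of two aryl benzyl ethers under neutral conditions; the chelated, electron-rich aryl ketones and the diarylmethane C–C bonds should not be reduced at atmospheric pressure.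

## Compound list

1 | 2,4,6-trihydroxytoluene | Cc1c(O)cc(O)cc1O | starting material
2 | 2-methylpropanoyl chloride | CC(C)C(=O)Cl | starting material
3 | 1-(2,4,6-trihydroxy-3-methylphenyl)-2-methylpropan-1-one | Cc1c(O)cc(O)c(C(=O)C(C)C)c1O | intermediate
4 | 1-[4,6-bis(benzyloxy)-2-hydroxy-3-methylphenyl]-2-methylpropan-1-one | Cc1c(OCc2ccccc2)cc(OCc2ccccc2)c(C(=O)C(C)C)c1O | intermediate
5 | 1-[4,6-bis(benzyloxy)-2-methoxy-3-methylphenyl]-2-methylpropan-1-one | COc1c(C)c(OCc2ccccc2)cc(OCc2ccccc2)c1C(=O)C(C)C | intermediate
6 | 1-[2,4-bis(benzyloxy)-3-(chloromethyl)-6-methoxy-5-methylphenyl]-2-methylpropan-1-one | COc1c(C)c(OCc2ccccc2)c(CCl)c(OCc2ccccc2)c1C(=O)C(C)C | intermediate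
7 | methyl 3-oxopentanoate | CCC(=O)CC(=O)OC | starting material
8 | methyl 2-{[2,6-bis(benzyloxy)-4-methoxy-3-methyl-5-(2-methylpropanoyl)phenyl]methyl}-3-oxopentanoate (racemic) | CCC(=O)C(Cc1c(OCc2ccccc2)c(C)c(OC)c(C(=O)C(C)C)c1OCc1ccccc1)C(=O)OC | intermediate
9 | methyl 2-{[2,6-bis(benzyloxy)-4-methoxy-3-methyl-5-(2-methylpropanoyl)phenyl]methyl}-3-(trimethylsilyloxy)pent-2-enoate (E/Z mixture) | CCC(O[Si](C)(C)C)=C(Cc1c(OCc2ccccc2)c(C)c(OC)c(C(=O)C(C)C)c1OCc1ccccc1)C(=O)OC | intermediate
10 | (1Z,3Z)-2-{[2,6-bis(benzyloxy)-4-methoxy-3-methyl-5-(2-methylpropanoyl)phenyl]methyl}-1-methoxy-1,3-bis(trimethylsilyloxy)penta-1,3-diene | C/C=C(O[Si](C)(C)C)/C(Cc1c(OCc2ccccc2)c(C)c(OC)c(C(=O)C(C)C)c1OCc1ccccc1)=C(/OC)O[Si](C)(C)C | intermediate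
11 | 3-methylbutanoyl chloride | CC(C)CC(=O)Cl | starting material
12 | N-methoxy-N,3-dimethylbutanamide | CC(C)CC(=O)N(C)OC | intermediate
13 | 2-chloro-1,1-dimethoxyethane | COC(CCl)OC | starting material
14 | lithium methoxyacetylide (not isolated) | [Li]C#COC | intermediate
15 | lithium 1-methoxy-3-[methoxy(methyl)amino]-5-methylhex-1-yn-3-olate (not isolated) | [Li]OC(CC(C)C)(C#COC)N(C)OC | intermediate
16 | 1-methoxy-5-methylhex-1-yn-3-one | COC#CC(=O)CC(C)C | intermediate
17 | 1-[5-{[2,6-bis(benzyloxy)-4-methoxy-3-methyl-5-(2-methylpropanoyl)phenyl]methyl}-2,6-dimethoxy-3-methyl-4,6-bis(trimethylsilyloxy)cyclohexa-1,4-dien-1-yl]-3-methylbutan-1-one (diastereomer mixture, not isolated) | COC1(O[Si](C)(C)C)C(Cc2c(OCc3ccccc3)c(C)c(OC)c(C(=O)C(C)C)c2OCc2ccccc2)=C(O[Si](C)(C)C)C(C)C(OC)=C1C(=O)CC(C)C | intermediate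
18 | 1-[3-{[2,6-bis(benzyloxy)-4-methoxy-3-methyl-5-(2-methylpropanoyl)phenyl]methyl}-2,4-dihydroxy-6-methoxy-5-methylphenyl]-3-methylbutan-1-one | COc1c(C)c(O)c(Cc2c(OCc3ccccc3)c(C)c(OC)c(C(=O)C(C)C)c2OCc2ccccc2)c(O)c1C(=O)CC(C)C | intermediate
19 | 1-[3-{[2,6-dihydroxy-4-methoxy-3-methyl-5-(2-methylpropanoyl)phenyl]methyl}-2,4-dihydroxy-6-methoxy-5-methylphenyl]-3-methylbutan-1-one | COc1c(C)c(O)c(Cc2c(O)c(C)c(OC)c(C(=O)C(C)C)c2O)c(O)c1C(=O)CC(C)C | target

## Step count and least certain steps

Total: 11 steps. Longest linear sequence: 9 steps (steps 1 to 7, 10 and 11). Steps 8 and 9 form the two-step side branch to ynone 16.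

**Step 10 (key step).**
- **Risk:** the cycloaddition may not take place, because the methoxy group raises the LUMO of the alkyne and the diene carries a bulky group on its central carbon. Slow desilylation of 10 back to the ketoester would then take over on prolonged heating.
- **Fallback:** ring A is made as a monomer by classical acylphloroglucinol chemistry and joined to ring B afterwards. The fallback sets out from 1, 11 and 6. Friedel–Crafts acylation of 1 with 11 (AlCl3) would give 1-(2,4,6-trihydroxy-3-methylphenyl)-3-methylbutan-1-one F1. Dibenzylation as in step 2 would give 1-[4,6-bis(benzyloxy)-2-hydroxy-3-methylphenyl]-3-methylbutan-1-one F2. Methylation as in step 3 would give 1-[4,6-bis(benzyloxy)-2-methoxy-3-methylphenyl]-3-methylbutan-1-one F3. Hydrogenolysis (H2, Pd/C) would give 1-(4,6-dihydroxy-2-methoxy-3-methylphenyl)-3-methylbutan-1-one F4. Friedel–Crafts C-benzylation of F4 at its only free ring carbon, between the two hydroxyls, with chloride 6 (ZnCl2 cat., CH2Cl2, rt) would return to the route at 18.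

**Step 7.**
- **Risk:** γ-deprotonation of the crowded enoate 9 may be incomplete, or C-silylation and enolisation of the ring B ketone may compete. The ketene acetal may also hydrolyse on handling.
- **Fallback:** the same cycloaddition is run on the unhindered parent diene and ring B is attached afterwards. The fallback sets out from 7, 16 and 6. Me3SiCl/Et3N would convert 7 into methyl 3-(trimethylsilyloxy)pent-2-enoate F5. LiN(iPr)2 and Me3SiCl would give (1Z,3Z)-1-methoxy-1,3-bis(trimethylsilyloxy)penta-1,3-diene F6. Heating F6 with 16 would give 1-[2,6-dimethoxy-3-methyl-4,6-bis(trimethylsilyloxy)cyclohexa-1,4-dien-1-yl]-3-methylbutan-1-one F7, which on acid work-up aromatises to 1-(4,6-dihydroxy-2-methoxy-3-methylphenyl)-3-methylbutan-1-one F4. C-benzylation of F4 with 6 as above would return to the route at 18.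

**Step 9.**
- **Risk:** the diethylamine present at the quench may add in conjugate fashion to the ynone as adduct 15 collapses, and the push-pull alkyne may hydrate during work-up.
- **Fallback:** the ketone is reached by oxidation instead of acylation. The fallback sets out from 14, generated from 13 as before. Addition of 14 to 3-methylbutanal F8 at −78 °C would give 1-methoxy-5-methylhex-1-yn-3-ol F9, which is not a Michael acceptor and can be freed of amine. Oxidation of F9 with MnO2 in CH2Cl2 under neutral conditions would return to the route at 16.

**Step 4.**
- **Risk:** the very electron-rich benzylic chloride may alkylate unreacted 5, giving a diarylmethane, and the Lewis acid may remove a benzyl ether.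
- **Fallback:** the carbon is introduced at the aldehyde oxidation level. The fallback sets out from 5. Vilsmeier–Haack formylation (POCl3, DMF) would give 2,6-bis(benzyloxy)-4-methoxy-3-methyl-5-(2-methylpropanoyl)benzaldehyde F10. NaBH4 at 0 °C should reduce the aldehyde in preference to the hindered ketone and give 1-[2,4-bis(benzyloxy)-3-(hydroxymethyl)-6-methoxy-5-methylphenyl]-2-methylpropan-1-one F11. SOCl2 in CH2Cl2 would return to the route at 6.

**Step 2.**
- **Risk:** discrimination between the two carbonyl-chelated hydroxyls in the second benzylation may be poor.
- **Fallback:** selectivity is sought in a cleavage instead of an alkylation. The fallback sets out from 3. Exhaustive benzylation (excess BnBr, K2CO3, DMF, 60 °C) would give 1-[2,4,6-tris(benzyloxy)-3-methylphenyl]-2-methylpropan-1-one F12. One equivalent of BCl3 at −78 °C should then remove the benzyl group that is both chelated to the ketone and twisted out of plane by its two neighbours, returning to the route at 4.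

## Further compounds

F1 | step 10 | 1-(2,4,6-trihydroxy-3-methylphenyl)-3-methylbutan-1-one | Cc1c(O)cc(O)c(C(=O)CC(C)C)c1O
F2 | step 10 | 1-[4,6-bis(benzyloxy)-2-hydroxy-3-methylphenyl]-3-methylbutan-1-one | Cc1c(OCc2ccccc2)cc(OCc2ccccc2)c(C(=O)CC(C)C)c1O
F3 | step 10 | 1-[4,6-bis(benzyloxy)-2-methoxy-3-methylphenyl]-3-methylbutan-1-one | COc1c(C)c(OCc2ccccc2)cc(OCc2ccccc2)c1C(=O)CC(C)C
F4 | step 10 | 1-(4,6-dihydroxy-2-methoxy-3-methylphenyl)-3-methylbutan-1-one | COc1c(C)c(O)cc(O)c1C(=O)CC(C)C
F5 | step 7 | methyl 3-(trimethylsilyloxy)pent-2-enoate | CCC(O[Si](C)(C)C)=CC(=O)OC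
F6 | step 7 | (1Z,3Z)-1-methoxy-1,3-bis(trimethylsilyloxy)penta-1,3-diene | C/C=C(O[Si](C)(C)C)/C=C(/OC)O[Si](C)(C)C
F7 | step 7 | 1-[2,6-dimethoxy-3-methyl-4,6-bis(trimethylsilyloxy)cyclohexa-1,4-dien-1-yl]-3-methylbutan-1-one | COC1(O[Si](C)(C)C)C=C(O[Si](C)(C)C)C(C)C(OC)=C1C(=O)CC(C)C
F8 | step 9 | 3-methylbutanal | CC(C)CC=O
F9 | step 9 | 1-methoxy-5-methylhex-1-yn-3-ol (racemic) | COC#CC(O)CC(C)C
F10 | step 4 | 2,6-bis(benzyloxy)-4-methoxy-3-methyl-5-(2-methylpropanoyl)benzaldehyde | COc1c(C)c(OCc2ccccc2)c(C=O)c(OCc2ccccc2)c1C(=O)C(C)C
F11 | step 4 | 1-[2,4-bis(benzyloxy)-3-(hydroxymethyl)-6-methoxy-5-methylphenyl]-2-methylpropan-1-one | COc1c(C)c(OCc2ccccc2)c(CO)c(OCc2ccccc2)c1C(=O)C(C)C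
F12 | step 2 | 1-[2,4,6-tris(benzyloxy)-3-methylphenyl]-2-methylpropan-1-one | Cc1c(OCc2ccccc2)cc(OCc2ccccc2)c(C(=O)C(C)C)c1OCc1ccccc1
A1 | alternative 1 | tribenzyl ether of the target with the C6' hydroxyl and C5' acyl group in place | COc1c(C)c(OCc2ccccc2)c(Cc2c(OCc3ccccc3)c(C)c(OC)c(C(=O)CC(C)C)c2OCc2ccccc2)c(O)c1C(=O)C(C)C
A2 | alternative 1 | ring B ortho-silylaryl triflate (trimethylsilyl on C5', triflate on C6') bridged to dibenzylated ring A | COc1c(C)c(OCc2ccccc2)c(Cc2c(OCc3ccccc3)c(C)c(OC)c(C(=O)CC(C)C)c2OCc2ccccc2)c(OS(=O)(=O)C(F)(F)F)c1[Si](C)(C)C
A3 | alternative 1 | 2-methylpropanoic acid | CC(C)C(=O)O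
A4 | alternative 2 | ring A phenol with C2 triisopropylsilyl ether and unsubstituted C3, joined to dibenzylated ring B | COc1cc(O[Si](C(C)C)(C(C)C)C(C)C)c(Cc2c(OCc3ccccc3)c(C)c(OC)c(C(=O)C(C)C)c2OCc2ccccc2)c(O)c1C
A5 | alternative 2 | 4-{[2,6-bis(benzyloxy)-4-methoxy-3-methyl-5-(2-methylpropanoyl)phenyl]methyl}-3-(triisopropylsilyloxy)cyclobut-2-en-1-one (racemic) | O=C1C=C(O[Si](C(C)C)(C(C)C)C(C)C)C1Cc1c(OCc2ccccc2)c(C)c(OC)c(C(=O)C(C)C)c1OCc1ccccc1
A6 | alternative 2 | 1-methoxyprop-1-yne | CC#COC
A7 | alternative 3 | ring A dibenzyl ether of the target | COc1c(C)c(O)c(Cc2c(OCc3ccccc3)c(C)c(OC)c(C(=O)CC(C)C)c2OCc2ccccc2)c(O)c1C(=O)C(C)C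
A8 | alternative 3 | 6-{2-[2,6-bis(benzyloxy)-4-methoxy-3-methyl-5-(3-methylbutanoyl)phenyl]ethyl}-4-methoxy-3-methyl-5-(2-methylpropanoyl)pyran-2-one | COc1c(C)c(=O)oc(CCc2c(OCc3ccccc3)c(C)c(OC)c(C(=O)CC(C)C)c2OCc2ccccc2)c1C(=O)C(C)C
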